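**Strategy.** The four C–CH3 bonds are disconnected last: both gem-dimethyl carbons of the two outer cyclohexadienone rings are traced back to the single unsubstituted aromatic CH of each outer ring in a fully aromatic, methylene-bridged tris(butyrylphloroglucinol). The key step exploits that in this nonaphenol only these two CH carbons, each flanked by two C–OH carbons, are unsubstituted, whereas every carbon of the central ring already bears the butyryl group, a hydroxyl or a CH2 bridge. Twofold C-methylation at each of them with iodomethane dearomatises both outer rings in one operation, closing no ring and creating no stereocentre. The trimer itself comes from phloroglucinol by acylation, bis-aminomethylation and quinone-methide coupling.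

Key step: step 4

Remark on the chemistry: the target has no stereocentre (each quaternary ring carbon carries two identical methyl groups), so it is achiral and no enantiomer has to be selected; it is drawn as one tautomer of its two enolised β-triketone rings.

Design choices: the trimer is methylated unprotected, because its phenoxides are the activating groups and any protecting group would add a removal step on a base- and acid-sensitive bridged product. The bis-Mannich base 5 is isolated and stored as its bis(hydroiodide), so that the electrophile is unmasked only in the presence of excess nucleophile; it is listed in neutral form.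

**Step 1**
Reactants: 1 phloroglucinol; 2 butyryl chloride
Product: 3 1-(2,4,6-trihydroxyphenyl)butan-1-one (butyrylphloroglucinol)
Conditions: AlCl3 (3.5 equiv), PhNO2–CH2Cl2, 0 → 45 °C; ice/aq HCl
Reagents that add atoms: butyryl chloride (2), CCCC(Cl)=O
Why: Friedel–Crafts acylation of the very electron-rich ring; the aluminium chelate of the first aryl ketone deactivates the ring towards a second acylation, and any ester formed at oxygen is carried on to the C-acyl product by Fries rearrangement under the same conditions.

**Step 2**
Reactants: 3 1-(2,4,6-trihydroxyphenyl)butan-1-one; 4 N,N-dimethylmethyleneiminium iodide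
Product: 5 1-{3,5-bis[(dimethylamino)methyl]-2,4,6-trihydroxyphenyl}butan-1-one (collected as its bis(hydroiodide))
Conditions: 4 (2.1 equiv), MeCN, 0 °C → rt, Ar, no base; salt filtered off
Reagents that add atoms: N,N-dimethylmethyleneiminium iodide (4), C=[N+](C)C.[I-]
Why: Mannich aminomethylation (electrophilic aromatic substitution by the preformed iminium ion) can occur only at the two remaining ring CH positions of 3, so a slight excess of 4 should drive it to the bis-adduct, and without added base both amines stay protonated by the hydrogen iodide formed, which keeps the product from losing amine before the coupling.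

**Step 3**
Reactants: 5 1-{3,5-bis[(dimethylamino)methyl]-2,4,6-trihydroxyphenyl}butan-1-one (as bis(hydroiodide)); 3 1-(2,4,6-trihydroxyphenyl)butan-1-one (8 equiv)
Product: 9 1-{3,5-bis[(3-butanoyl-2,4,6-trihydroxyphenyl)methyl]-2,4,6-trihydroxyphenyl}butan-1-one, via first quinone methide 6 (not isolated), via dimer Mannich base 7 (not isolated), via second quinone methide 8 (not isolated)
Conditions: NaOAc (2.2 equiv), AcOH–1,4-dioxane, 80 °C, Ar; excess 3 recovered
Reagents that add atoms: 1-(2,4,6-trihydroxyphenyl)butan-1-one (3, two equivalents incorporated), CCCC(=O)c1c(O)cc(O)cc1O
Why: On buffered heating each ortho-hydroxybenzylammonium arm loses dimethylamine to give an ortho-quinone methide that is captured by C-selective conjugate (Michael) addition of the phloroglucinol ring of 3 and rearomatisation, the known alkylation of carbon nucleophiles by phenolic Mannich bases; the electrophile sits on the ring that becomes fully substituted, and the large excess of 3 makes capture by the free CH of an already coupled ring improbable.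

**Step 4**
Reactants: 9 1-{3,5-bis[(3-butanoyl-2,4,6-trihydroxyphenyl)methyl]-2,4,6-trihydroxyphenyl}butan-1-one; 10 iodomethane
Product: 12 1-{3,5-bis[(5-butanoyl-2,6-dihydroxy-3,3-dimethyl-4-oxocyclohexa-1,5-dien-1-yl)methyl]-2,4,6-trihydroxyphenyl}butan-1-one, via di-C-methyl aromatic trimer 11 (not isolated)
Conditions: NaOMe (8 equiv), degassed MeOH, Ar, 0 °C; MeI (4.2 equiv) added slowly, 0 °C → rt; 1 M HCl to pH 2; crystallisation
Reagents that add atoms: iodomethane (10), CI
Why: Methoxide turns 9 into its polyphenoxide, and each outer ring attacks iodomethane (SN2) through its one unsubstituted ring carbon, regains aromaticity by tautomerisation and is methylated once more at that carbon, which then is quaternary and locks the ring as a non-aromatic β-triketone enolate. The closest known reaction is the methoxide/iodomethane C,C-dimethylation of acylphloroglucinols to acylfilicinic acids (alkylative dearomatisation), run here at both ends of one molecule. No ring is closed and no stereocentre arises, because each new quaternary carbon carries two identical methyl groups. The step needs site selectivity among the ring carbons and carbon- over oxygen-alkylation: the first methyl group can only find the free CH, the second should prefer this methyl-bearing carbon over the more crowded bridge-bearing carbons of the outer and central rings, and hydrogen bonding by methanol shields the phenoxide oxygens. The reaction should stop by itself, since a dimethylated ring is a delocalised triketone enolate of low nucleophilicity and the base charge (four equivalents end as sodium iodide, the rest stays bound as phenoxide) leaves almost no free methoxide to consume iodomethane or to promote bridge exchange. Acidification then protonates the enolates and 12 should be obtained by crystallisation.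

**Compound list**
1 | phloroglucinol (benzene-1,3,5-triol) | Oc1cc(O)cc(O)c1 | starting material
2 | butyryl chloride | CCCC(Cl)=O | starting material
3 | 1-(2,4,6-trihydroxyphenyl)butan-1-one (butyrylphloroglucinol) | CCCC(=O)c1c(O)cc(O)cc1O | intermediate
4 | N,N-dimethylmethyleneiminium iodide | C=[N+](C)C.[I-] | starting material
5 | 1-{3,5-bis[(dimethylamino)methyl]-2,4,6-trihydroxyphenyl}butan-1-one (handled as bis(hydroiodide)) | CCCC(=O)c1c(O)c(CN(C)C)c(O)c(CN(C)C)c1O | intermediate
6 | first ortho-quinone methide: 2-butanoyl-4-[(dimethylamino)methyl]-3,5-dihydroxy-6-methylidenecyclohexa-2,4-dien-1-one | CCCC(=O)C1=C(O)C(CN(C)C)=C(O)C(=C)C1=O | intermediate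
7 | dimer Mannich base: 1-{3-[(3-butanoyl-2,4,6-trihydroxyphenyl)methyl]-5-[(dimethylamino)methyl]-2,4,6-trihydroxyphenyl}butan-1-one | CCCC(=O)c1c(O)c(CN(C)C)c(O)c(Cc2c(O)cc(O)c(C(=O)CCC)c2O)c1O | intermediate
8 | second ortho-quinone methide: 2-butanoyl-4-[(3-butanoyl-2,4,6-trihydroxyphenyl)methyl]-3,5-dihydroxy-6-methylidenecyclohexa-2,4-dien-1-one | CCCC(=O)C1=C(O)C(Cc2c(O)cc(O)c(C(=O)CCC)c2O)=C(O)C(=C)C1=O | intermediate
9 | methylene-bridged tris(butyrylphloroglucinol): 1-{3,5-bis[(3-butanoyl-2,4,6-trihydroxyphenyl)methyl]-2,4,6-trihydroxyphenyl}butan-1-one | CCCC(=O)c1c(O)cc(O)c(Cc2c(O)c(Cc3c(O)cc(O)c(C(=O)CCC)c3O)c(O)c(C(=O)CCC)c2O)c1O | intermediate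
10 | iodomethane | CI | starting material
11 | di-C-methyl aromatic trimer: 1-{3,5-bis[(3-butanoyl-2,4,6-trihydroxy-5-methylphenyl)methyl]-2,4,6-trihydroxyphenyl}butan-1-one | CCCC(=O)c1c(O)c(C)c(O)c(Cc2c(O)c(Cc3c(O)c(C)c(O)c(C(=O)CCC)c3O)c(O)c(C(=O)CCC)c2O)c1O | intermediate
12 | target trimer (achiral; constitution of filixic acid BBB): 1-{3,5-bis[(5-butanoyl-2,6-dihydroxy-3,3-dimethyl-4-oxocyclohexa-1,5-dien-1-yl)methyl]-2,4,6-trihydroxyphenyl}butan-1-one | CCCC(=O)C1=C(O)C(Cc2c(O)c(CC3=C(O)C(C)(C)C(=O)C(C(=O)CCC)=C3O)c(O)c(C(=O)CCC)c2O)=C(O)C(C)(C)C1=O | target

**Totals**
Total step count: 4. Longest linear sequence: 4 steps (1 → 3 → 5 → 9 → 12).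

**Steps most likely to fail**

Step 4. The second or an extra methyl group may be delivered to a bridge-bearing carbon of an outer or the central ring, oxygen may be methylated, methylation may stop short, or the methylene bridges may exchange between rings in the basic medium, so that a family of homologues forms instead of one product. The fallback sets out from 3 and 5 and comes back at 12; it moves the dearomatisation in front of the coupling. Monomer 3 is C,C-dimethylated with NaOMe/MeI in MeOH, the established preparation of acylfilicinic acids, to 2-butanoyl-3,5-dihydroxy-6,6-dimethylcyclohexa-2,4-dien-1-one (butyrylfilicinic acid) F1, which is purified at this small-molecule stage from its mono- and trimethyl congeners. An excess of F1 is then alkylated at its only ring CH by the two quinone methides released from 5 under the conditions of step 3, which should give 12 directly, so that no methyl group is ever installed in the presence of a bridge.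

Step 3. A quinone methide may be captured by the free CH of an already coupled outer ring (chain growth to higher oligomers), the bridges may redistribute on prolonged heating, or amine loss from the protonated arms may be too slow. The fallback sets out from 5 and comes back at 9; it changes the leaving group so that the quinone methide forms at room temperature. The free base of 5 is N-methylated on both arms with iodomethane in acetone at 0 °C, from which the bis(trimethylammonium) diiodide F2 should precipitate. F2 is then added in portions to excess 3 and NaHCO3 in aqueous acetonitrile at 20 °C, where 1,4-elimination of trimethylamine and Michael capture by 3 should give 9 under kinetic control.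

Step 2. The second aminomethylation may stall on the ring that carries the first ammonium arm, the mono-adduct may lose amine and condense with itself, or the iminium ion may attack the carbon alpha to the ketone. The fallback sets out from 3 and comes back at 9; it uses classical amine-free formaldehyde bridging. Excess 3 is condensed with aqueous formaldehyde in dilute aqueous NaOH at 0 °C to the methylene-bridged dimer bis(3-butanoyl-2,4,6-trihydroxyphenyl)methane F3. A second formaldehyde condensation between F3 and further 3 then gives 9, which is separated from recovered dimer and higher oligomers by chromatography. This bypasses 5 and step 3 at the price of a statistical product distribution.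

**Further compounds**
F1 | step 4 | 2-butanoyl-3,5-dihydroxy-6,6-dimethylcyclohexa-2,4-dien-1-one (butyrylfilicinic acid) | CCCC(=O)C1=C(O)C=C(O)C(C)(C)C1=O
F2 | step 3 | 1-{2,4,6-trihydroxy-3,5-bis[(trimethylammonio)methyl]phenyl}butan-1-one diiodide | CCCC(=O)c1c(O)c(C[N+](C)(C)C)c(O)c(C[N+](C)(C)C)c1O.[I-].[I-]
F3 | step 2 | bis(3-butanoyl-2,4,6-trihydroxyphenyl)methane | CCCC(=O)c1c(O)cc(O)c(Cc2c(O)cc(O)c(C(=O)CCC)c2O)c1O
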